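## Retrosynthetic overview

- **Key disconnection, O1–C2 (C–O):** the 2H-chromene is the oxa-6π valence isomer of a vinyl o-quinone methide, which is a tautomer of 2,5-dimethyl-3-phytyl-1,4-benzoquinone. A catalytic enantioselective cycloisomerization closes this bond last and sets C2 (S).
- **Quinone from phytylhydroquinone** by simple dehydrogenation; no protecting groups.
- **Aryl–C1′ disconnection (Friedel–Crafts):** 2,5-dimethylhydroquinone plus natural (E,7R,11R)-phytol. The symmetric hydroquinone gives one regioisomer, and phytol supplies C4′ and C8′.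
- **Ring order:** the benzene ring is bought; the pyran ring is the only ring made and is closed last through the C–O bond.

Assumption: "phytol" is the natural (2E,7R,11R) grade (≥97% E); the sense of induction in step 3 is to be established in a first screen, and the catalyst pseudoenantiomer that furnishes 6 is the one used.

The target SMILES corresponds to (2S,4′R,8′R)-3,4-dehydro-β-tocopherol, with the 5,8-dimethyl pattern.

## Route

Step 1
Reactants: 1 2,5-dimethylbenzene-1,4-diol (2,5-dimethylhydroquinone); 2 natural phytol, (2E,7R,11R)-3,7,11,15-tetramethylhexadec-2-en-1-ol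
Product: 3 2,5-dimethyl-3-[(2E,7R,11R)-3,7,11,15-tetramethylhexadec-2-en-1-yl]benzene-1,4-diol (phytylhydroquinone)
Conditions: BF3·OEt2 (0.5 equiv), 1 (3 equiv), 1,4-dioxane, 25→45 °C, N2, 4 h; crude 3 freed from excess 1 by hexane/aqueous MeOH partition
Reagents that add atoms: none
Why: Friedel–Crafts allylation in which BF3-ionised phytol attacks through its primary allylic terminus at one of the two symmetry-equivalent free ring positions (each ortho to OH), so only one regioisomer can form; in dioxane the ion-paired allyl cation is expected to keep the E geometry to about 9:1, excess 1 suppresses dialkylation, the mild temperature avoids acid closure to the chroman, and C7/C11 of phytol are untouched (no new stereocentre).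

Step 2
Reactants: 3 2,5-dimethyl-3-[(2E,7R,11R)-3,7,11,15-tetramethylhexadec-2-en-1-yl]benzene-1,4-diol
Product: 4 2,5-dimethyl-3-[(2E,7R,11R)-3,7,11,15-tetramethylhexadec-2-en-1-yl]cyclohexa-2,5-diene-1,4-dione (phytylquinone)
Conditions: Ag2O (2.5 equiv), Et2O, 23 °C, dark, 30 min, filter; chromatography on AgNO3-impregnated SiO2 to remove the minor (Z)-isomer
Reagents that add atoms: none
Why: Hydroquinone-to-quinone dehydrogenation with Ag2O under neutral anhydrous conditions leaves the trisubstituted alkene and the two stereocentres alone, and short contact time with immediate filtration avoids premature cyclization (no new stereocentre).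

Step 3
Reactants: 4 2,5-dimethyl-3-[(2E,7R,11R)-3,7,11,15-tetramethylhexadec-2-en-1-yl]cyclohexa-2,5-diene-1,4-dione
Product: 6 (2S)-2,5,8-trimethyl-2-[(4R,8R)-4,8,12-trimethyltridecyl]-2H-chromen-6-ol, via (Z)-vinyl o-quinone methide 5 (not isolated)
Conditions: squaramide from 9-amino-9-deoxy-epi-quinidine or -epi-quinine and 3,5-bis(trifluoromethyl)aniline (10 mol%, the pseudoenantiomer that gives 2S), toluene (0.1 M), 25–40 °C, Ar, dark, 24–48 h
Reagents that add atoms: none
Why: Proposed new method: catalytic enantioselective prenylquinone-to-chromenol cycloisomerization; the squaramide N–H pair binds the C1 carbonyl of 4 and acidifies the doubly allylic C1′–H2, which the quinuclidine nitrogen removes (vinylogous enolization), so the (Z)-vinyl o-quinone methide 5 is generated as a contact ion pair/hydrogen-bonded complex with the catalyst lying across one π-face between O1 and the C1′/O4 edge; the thermally allowed disrotatory oxa-6π closure, driven by re-aromatisation and expected to be faster than catalyst release, can then swing C3′ only toward the uncovered face, O4 adds to the Si face of C3′ and, because the side-chain alkene is E, this gives C2 as S while forming the O1–C2 bond and the pyran ring irreversibly; closest known reactions are the achiral amine-mediated (pyridine or Et3N) isomerization of prenylquinones to chromenols without control at C2, cinchona-squaramide-catalysed vinylogous deprotonations and olefin isomerizations, and chiral ion-pair-controlled 6π electrocyclizations.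

## Compound list

1 | 2,5-dimethylbenzene-1,4-diol (2,5-dimethylhydroquinone) | Cc1cc(O)c(C)cc1O | starting material
2 | natural phytol, (2E,7R,11R)-3,7,11,15-tetramethylhexadec-2-en-1-ol | OC/C=C(\C)CCC[C@H](C)CCC[C@H](C)CCCC(C)C | starting material
3 | 2,5-dimethyl-3-[(2E,7R,11R)-3,7,11,15-tetramethylhexadec-2-en-1-yl]benzene-1,4-diol | Cc1cc(O)c(C)c(C/C=C(\C)CCC[C@H](C)CCC[C@H](C)CCCC(C)C)c1O | intermediate
4 | 2,5-dimethyl-3-[(2E,7R,11R)-3,7,11,15-tetramethylhexadec-2-en-1-yl]cyclohexa-2,5-diene-1,4-dione | CC1=CC(=O)C(C)=C(C/C=C(\C)CCC[C@H](C)CCC[C@H](C)CCCC(C)C)C1=O | intermediate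
5 | (6Z)-4-hydroxy-2,5-dimethyl-6-[(2E,7R,11R)-3,7,11,15-tetramethylhexadec-2-en-1-ylidene]cyclohexa-2,4-dien-1-one (vinyl o-quinone methide, catalyst-bound) | O=C1C(C)=CC(O)=C(C)/C1=C/C=C(\C)CCC[C@H](C)CCC[C@H](C)CCCC(C)C | intermediate
6 | (2S)-2,5,8-trimethyl-2-[(4R,8R)-4,8,12-trimethyltridecyl]-2H-chromen-6-ol | Cc1cc(O)c(C)c2c1O[C@@](C)(CCC[C@H](C)CCC[C@H](C)CCCC(C)C)C=C2 | target

## Step count and risks

Total steps: 3. Longest linear sequence: 3 (from 1 or 2).

**Most likely to fail: step 3 (the new cycloisomerization).** Turnover with a tertiary-amine base may be slow. Selectivity at C2 may be low if 5 leaves the catalyst before closing. The dienolate may also be protonated at C3′ to give the conjugated side-chain isomer. The fallback uses known chemistry, sets out from 4 and returns at 6. Quinone 4 is heated in pyridine at reflux under Ar in the dark, the classical prenylquinone-to-chromenol isomerization. It passes through the same intermediate 5 and gives a 1:1 mixture of 6 and its C2 epimer, (2R)-2,5,8-trimethyl-2-[(4R,8R)-4,8,12-trimethyltridecyl]-2H-chromen-6-ol F5. The two diastereomers are separated by preparative HPLC on a cellulose tris(3,5-dimethylphenylcarbamate) phase (hexane/i-PrOH), and F5 is discarded. The same run supplies the 1:1 reference sample for the assay of step 3.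

**Second: step 1 (Friedel–Crafts phytylation).** The allyl cation can erode the E geometry, and acid can close 3 to the chroman or dialkylate. The fallback sets out from 2 and returns at 4, bypassing 3:
- Phytol 2 is converted with PBr3 (Et2O, −10 °C) into phytyl bromide F1, (2E,7R,11R)-1-bromo-3,7,11,15-tetramethylhexadec-2-ene.
- Commercial 1,4-dimethoxy-2,5-dimethylbenzene F2 is lithiated at one of its two equivalent ring positions (n-BuLi, TMEDA, Et2O, 0→23 °C) and transmetalated with CuBr·SMe2 (0.5 equiv).
- The resulting cuprate is alkylated with F1 in an SN2 coupling that retains the E geometry, giving 1,4-dimethoxy-2,5-dimethyl-3-[(2E,7R,11R)-3,7,11,15-tetramethylhexadec-2-en-1-yl]benzene F3.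
- Oxidative demethylation with (NH4)2Ce(NO3)6 (MeCN/H2O, 0 °C) gives 4 directly.

**Third: step 2 (oxidation and geometric purification).** The basic Ag2O surface, or a long chromatography of the quinone, may trigger uncontrolled cyclization, and the E/Z separation may be incomplete at the quinone stage. The fallback sets out from 3 and returns at 4:
- Crude 3 is acetylated (Ac2O, pyridine, DMAP) to the air-stable 2,5-dimethyl-3-[(2E,7R,11R)-3,7,11,15-tetramethylhexadec-2-en-1-yl]-1,4-phenylene diacetate F4.
- The (Z)-isomer and chroman by-products are removed at this protected stage on AgNO3-impregnated SiO2.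
- The esters are cleaved reductively with LiAlH4 (THF, 0 °C), and the liberated hydroquinone is oxidised in the acidic work-up with aqueous FeCl3.
- This gives geometrically pure 4, which needs only a short silica plug and never meets a basic oxidant.

## Further compounds

F1 | step 1 | (2E,7R,11R)-1-bromo-3,7,11,15-tetramethylhexadec-2-ene | BrC/C=C(\C)CCC[C@H](C)CCC[C@H](C)CCCC(C)C
F2 | step 1 | 1,4-dimethoxy-2,5-dimethylbenzene | COc1cc(C)c(OC)cc1C
F3 | step 1 | 1,4-dimethoxy-2,5-dimethyl-3-[(2E,7R,11R)-3,7,11,15-tetramethylhexadec-2-en-1-yl]benzene | COc1cc(C)c(OC)c(C/C=C(\C)CCC[C@H](C)CCC[C@H](C)CCCC(C)C)c1C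
F4 | step 2 | 2,5-dimethyl-3-[(2E,7R,11R)-3,7,11,15-tetramethylhexadec-2-en-1-yl]-1,4-phenylene diacetate | CC(=O)Oc1cc(C)c(OC(C)=O)c(C/C=C(\C)CCC[C@H](C)CCC[C@H](C)CCCC(C)C)c1C
F5 | step 3 | (2R)-2,5,8-trimethyl-2-[(4R,8R)-4,8,12-trimethyltridecyl]-2H-chromen-6-ol | Cc1cc(O)c(C)c2c1O[C@](C)(CCC[C@H](C)CCC[C@H](C)CCCC(C)C)C=C2
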